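**Strategy.** The saturated C17 chain is cut on both sides of its central methylene C8, which enters as the S–C–S carbon of 1,3-dithiane, a masked CH2 dianion. The key step exploits the run of thirteen unfunctionalised methylenes C2–C14 between benzylic C1 on the resorcinol ring and the C15–C17 hydroxypropyl end: about C8 they fall into two equal six-carbon arms (C2–C7 and C9–C14), both drawn from 1-bromo-6-chlorohexane. One flask unites three components and forms the C7–C8 and C8–C9 bonds by two successive SN2 alkylations. The precursors are two primary iodides: a benzyl-protected 5-(7-iodoheptyl)resorcinol and the TBS ether of (S)-9-iodononan-2-ol, whose stereocentre stems from (S)-propylene oxide.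

Key step: step 7

Assumption: the chain is numbered from the benzylic carbon (C1) to the terminal methyl (C17), the single stereocentre C16 is (S), and compounds 1, 3, 6 and 10 are taken as purchasable. The Grignard reagent 2 is made once as a stock solution and divided between the two arms.

Step 1
Reactants: 1 1-bromo-6-chlorohexane
Product: 2 (6-chlorohexyl)magnesium bromide (titrated THF solution)
Conditions: Mg turnings (1.3 equiv), THF, 30–35 °C; titrate; store under Ar
Reagents that add atoms: magnesium, [Mg]
Why: Grignard reagent formation, in which magnesium inserts into the weaker C–Br bond far faster than into C–Cl, so that below 40 °C the primary chloride is carried through unchanged and one batch of reagent serves both arms.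

Step 2
Reactants: 2 (6-chlorohexyl)magnesium bromide; 3 3,5-bis(benzyloxy)benzyl bromide
Product: 4 1,3-bis(benzyloxy)-5-(7-chloroheptyl)benzene
Conditions: 3, Li2CuCl4 (3 mol%), THF, −20 °C; 2 (1.2 equiv, THF solution) added dropwise, −20 → 0 °C; aq. NH4Cl
Reagents that add atoms: none
Why: Kochi-type Li2CuCl4-catalysed sp3–sp3 cross-coupling of a primary alkyl Grignard reagent with an activated benzylic bromide, run at low temperature with slow addition so that the primary alkyl chloride stays inert and homocoupling is limited.

Step 3
Reactants: 4 1,3-bis(benzyloxy)-5-(7-chloroheptyl)benzene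
Product: 5 1,3-bis(benzyloxy)-5-(7-iodoheptyl)benzene
Conditions: NaI (3 equiv), 2-butanone, reflux
Reagents that add atoms: sodium iodide, [Na+].[I-]
Why: Finkelstein halide exchange (SN2) on an unhindered primary chloride, driven by precipitation of NaCl from the ketone solvent, with the benzyl ethers inert.

Step 4
Reactants: 2 (6-chlorohexyl)magnesium bromide; 6 (S)-propylene oxide
Product: 7 (S)-9-chlorononan-2-ol
Conditions: 2 (THF solution), CuI (10 mol%), THF, −30 °C; 6, −30 → 0 °C; aq. NH4Cl
Reagents that add atoms: none
Why: CuI-catalysed SN2 opening of a terminal epoxide by a Grignard reagent occurs at the unsubstituted CH2 (C15), so the C16–O bond is never broken and the (S) configuration of 6 passes unchanged into 7, while the copper catalyst suppresses bromohydrin formation.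

Step 5
Reactants: 7 (S)-9-chlorononan-2-ol
Product: 8 (S)-tert-butyl[(9-chlorononan-2-yl)oxy]dimethylsilane
Conditions: TBSCl, imidazole, DMF, rt
Reagents that add atoms: tert-butyldimethylsilyl chloride (TBSCl), CC(C)(C)[Si](C)(C)Cl
Why: Corey silylation of a secondary alcohol with TBSCl and imidazole, under mildly basic conditions that leave the primary chloride and the stereocentre untouched.

Step 6
Reactants: 8 (S)-tert-butyl[(9-chlorononan-2-yl)oxy]dimethylsilane
Product: 9 (S)-tert-butyl[(9-iodononan-2-yl)oxy]dimethylsilane
Conditions: NaI (3 equiv), 2-butanone, reflux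
Reagents that add atoms: sodium iodide, [Na+].[I-]
Why: Finkelstein halide exchange (SN2) at the primary chloride under neutral conditions that a secondary TBS ether tolerates.

Step 7
Reactants: 10 1,3-dithiane; 9 (S)-tert-butyl[(9-iodononan-2-yl)oxy]dimethylsilane; 5 1,3-bis(benzyloxy)-5-(7-iodoheptyl)benzene
Product: 14 2-[7-(3,5-bis(benzyloxy)phenyl)heptyl]-2-[(8S)-8-(tert-butyldimethylsilyloxy)nonyl]-1,3-dithiane, via 2-lithio-1,3-dithiane 11 (not isolated), via monoalkyl dithiane 12 (not isolated), via lithiated monoalkyl dithiane 13 (not isolated)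
Conditions: 10 (1.05 equiv), n-BuLi (1.05 equiv), THF, −30 °C; 9, −78 → 0 °C; n-BuLi (1.05 equiv), −20 °C; 5, DMPU, −78 °C → rt
Reagents that add atoms: none
Why: n-BuLi removes the S–CH–S hydrogen of 10 to give the sulfur-stabilised carbanion 11, which displaces iodide from 9 by SN2 (C8–C9 bond) to give 12; a second deprotonation at the same carbon gives 13, which displaces iodide from 5 (C7–C8 bond), so the dithiane carbon serves as a doubly nucleophilic CH2 equivalent. The closest known reaction type is the Corey–Seebach sequential dialkylation of 1,3-dithiane with primary halides. No ring is closed and no stereocentre is created; C16 sits seven bonds from the electrophilic carbon C9 and its C–O bond is not involved, so the (S) configuration is untouched. The selectivity required is chemoselectivity: one alkylation per metalation, substitution rather than elimination, and no metalation of the ether groups. It is secured by one equivalent of base per stage, by unbranched primary iodides, and by the order of addition. The silyl-ether arm 9 goes in first so that free n-BuLi in the second metalation meets only an inert TBS ether, whereas the bis(benzyloxy)arene of 5, whose ring C–H between the two oxygens and OCH2Ph hydrogens are prone to lithiation, enters last, when only the dithianyl anion 13 is present.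

Step 8
Reactants: 14 2-[7-(3,5-bis(benzyloxy)phenyl)heptyl]-2-[(8S)-8-(tert-butyldimethylsilyloxy)nonyl]-1,3-dithiane
Product: 15 tert-butyl{[(2S)-17-(3,5-bis(benzyloxy)phenyl)heptadecan-2-yl]oxy}dimethylsilane
Conditions: Raney Ni (W-2, excess), EtOH/THF, 50 °C
Reagents that add atoms: none
Why: Mozingo reductive desulfurization, in which hydrogen-loaded Raney Ni cleaves both C–S bonds and turns the thioketal carbon C8 into CH2, while the TBS ether is inert and shields the C16 carbinol from nickel-mediated dehydrogenation and epimerisation, and moderate temperature without added H2 should spare the aryl benzyl ethers.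

Step 9
Reactants: 15 tert-butyl{[(2S)-17-(3,5-bis(benzyloxy)phenyl)heptadecan-2-yl]oxy}dimethylsilane
Product: 17 hansfordiol A, via silyl-protected resorcinol 16 (not isolated)
Conditions: H2 (1 atm), Pd/C (10 wt% Pd), EtOAc/MeOH, rt; filter; HCl (1.25 M in MeOH), rt
Reagents that add atoms: none
Why: Pd-catalysed hydrogenolysis of the two aryl benzyl ethers (feasible now that sulfur is gone) gives 16, and acid-catalysed methanolysis of the secondary TBS ether in the same pot frees the alcohol without breaking the C16–O bond, so the (S) configuration is retained.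

**Compound list**

1 | 1-bromo-6-chlorohexane | ClCCCCCCBr | starting material
2 | (6-chlorohexyl)magnesium bromide | ClCCCCCC[Mg]Br | intermediate
3 | 3,5-bis(benzyloxy)benzyl bromide | BrCc1cc(OCc2ccccc2)cc(OCc2ccccc2)c1 | starting material
4 | 1,3-bis(benzyloxy)-5-(7-chloroheptyl)benzene | ClCCCCCCCc1cc(OCc2ccccc2)cc(OCc2ccccc2)c1 | intermediate
5 | 1,3-bis(benzyloxy)-5-(7-iodoheptyl)benzene | ICCCCCCCc1cc(OCc2ccccc2)cc(OCc2ccccc2)c1 | intermediate
6 | (S)-propylene oxide, (S)-2-methyloxirane | C[C@H]1CO1 | starting material
7 | (S)-9-chlorononan-2-ol | C[C@H](O)CCCCCCCCl | intermediate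
8 | (S)-tert-butyl[(9-chlorononan-2-yl)oxy]dimethylsilane | C[C@H](O[Si](C)(C)C(C)(C)C)CCCCCCCCl | intermediate
9 | (S)-tert-butyl[(9-iodononan-2-yl)oxy]dimethylsilane | C[C@H](O[Si](C)(C)C(C)(C)C)CCCCCCCI | intermediate
10 | 1,3-dithiane | C1CSCSC1 | starting material
11 | 2-lithio-1,3-dithiane | [Li]C1SCCCS1 | intermediate
12 | 2-[(8S)-8-(tert-butyldimethylsilyloxy)nonyl]-1,3-dithiane | C[C@H](O[Si](C)(C)C(C)(C)C)CCCCCCCC1SCCCS1 | intermediate
13 | 2-lithio-2-[(8S)-8-(tert-butyldimethylsilyloxy)nonyl]-1,3-dithiane | C[C@H](O[Si](C)(C)C(C)(C)C)CCCCCCCC1([Li])SCCCS1 | intermediate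
14 | 2-[7-(3,5-bis(benzyloxy)phenyl)heptyl]-2-[(8S)-8-(tert-butyldimethylsilyloxy)nonyl]-1,3-dithiane | C[C@H](O[Si](C)(C)C(C)(C)C)CCCCCCCC1(CCCCCCCc2cc(OCc3ccccc3)cc(OCc3ccccc3)c2)SCCCS1 | intermediate
15 | tert-butyl{[(2S)-17-(3,5-bis(benzyloxy)phenyl)heptadecan-2-yl]oxy}dimethylsilane | C[C@H](O[Si](C)(C)C(C)(C)C)CCCCCCCCCCCCCCCc1cc(OCc2ccccc2)cc(OCc2ccccc2)c1 | intermediate
16 | 5-[(16S)-16-(tert-butyldimethylsilyloxy)heptadecyl]benzene-1,3-diol | C[C@H](O[Si](C)(C)C(C)(C)C)CCCCCCCCCCCCCCCc1cc(O)cc(O)c1 | intermediate
17 | hansfordiol A, 5-[(16S)-16-hydroxyheptadecyl]benzene-1,3-diol | C[C@H](O)CCCCCCCCCCCCCCCc1cc(O)cc(O)c1 | target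

**Step count and risk**

Total steps: 9. Longest linear sequence: 7 steps (steps 1, 4, 5, 6, 7, 8, 9, from 1 and 6). The aryl arm (steps 2, 3) branches from the same Grignard solution 2 and joins at step 7.

Steps most likely to fail:

1. **Step 7.** The second metalation of the hindered 2-alkyl dithiane may be incomplete, or the tertiary carbanion may act as a base and eliminate HI from the second iodide. Either would leave mono-alkylated material and an alkene in place of the three-component product. The fallback replaces the dithiane by a sulfone linchpin and sets out from 9. Methyl phenyl sulfone (CS(=O)(=O)c1ccccc1) is lithiated (n-BuLi, THF, −78 °C, anion in excess) and alkylated with 9 to give tert-butyldimethyl{[(2S)-10-(phenylsulfonyl)decan-2-yl]oxy}silane F1. F1 is deprotonated again (n-BuLi, THF, −78 °C), where the more acidic and less basic α-sulfonyl carbanion forms fast and substitutes cleanly, and is alkylated with 5 (DMPU) to give tert-butyl{[(2S)-17-(3,5-bis(benzyloxy)phenyl)-10-(phenylsulfonyl)heptadecan-2-yl]oxy}dimethylsilane F2, as a mixture of epimers at C8 that is of no consequence. Reductive desulfonylation (Na/Hg, Na2HPO4, MeOH/THF, −20 °C) then returns to the route at 15, which also bypasses step 8.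

2. **Step 2.** Halogen–metal exchange at the benzylic bromide followed by homocoupling to the bibenzyl may erode the cross-coupling. The fallback builds the C1–C2 bond by olefination and sets out from 1. PPh3 (MeCN, reflux) displaces the bromide selectively to give (6-chlorohexyl)triphenylphosphonium bromide F3. Its ylide (NaN(SiMe3)2, THF, −78 °C, aldehyde added at once) is condensed with commercial 3,5-bis(benzyloxy)benzaldehyde (O=Cc1cc(OCc2ccccc2)cc(OCc2ccccc2)c1) to give 1,3-bis(benzyloxy)-5-[(Z)-7-chlorohept-1-en-1-yl]benzene F4, whose alkene geometry is irrelevant. Diimide reduction (TsNHNH2, NaOAc, DME/H2O, reflux) saturates the alkene without hydrogenolysis of the benzyl ethers or the C–Cl bond and returns to the route at 4.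

3. **Step 8.** Over-reduction on nickel (premature hydrogenolysis of the aryl benzyl ethers) or incomplete hydrogen transfer (stalling at alkene or thioether stages) may give a mixture. The fallback removes sulfur by hydrolysis and the oxygen by hydrazone reduction, and sets out from 14. Alkylative hydrolysis (MeI, CaCO3, MeCN/H2O, 45 °C) gives (16S)-1-(3,5-bis(benzyloxy)phenyl)-16-(tert-butyldimethylsilyloxy)heptadecan-8-one F5. Condensation with TsNHNH2 (EtOH, rt) gives N'-[(16S)-1-(3,5-bis(benzyloxy)phenyl)-16-(tert-butyldimethylsilyloxy)heptadecan-8-ylidene]-4-methylbenzenesulfonohydrazide F6. Kabalka reduction (catecholborane, CHCl3, 0 °C; then NaOAc·3H2O, reflux) converts C=N into CH2 under conditions that benzyl and TBS ethers tolerate, and returns to the route at 15.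

**Further compounds**

F1 | step 7 | tert-butyldimethyl{[(2S)-10-(phenylsulfonyl)decan-2-yl]oxy}silane | C[C@H](O[Si](C)(C)C(C)(C)C)CCCCCCCCS(=O)(=O)c1ccccc1
F2 | step 7 | tert-butyl{[(2S)-17-(3,5-bis(benzyloxy)phenyl)-10-(phenylsulfonyl)heptadecan-2-yl]oxy}dimethylsilane | C[C@H](O[Si](C)(C)C(C)(C)C)CCCCCCCC(CCCCCCCc1cc(OCc2ccccc2)cc(OCc2ccccc2)c1)S(=O)(=O)c1ccccc1
F3 | step 2 | (6-chlorohexyl)triphenylphosphonium bromide | ClCCCCCC[P+](c1ccccc1)(c1ccccc1)c1ccccc1.[Br-]
F4 | step 2 | 1,3-bis(benzyloxy)-5-[(Z)-7-chlorohept-1-en-1-yl]benzene | ClCCCCC/C=C\c1cc(OCc2ccccc2)cc(OCc2ccccc2)c1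
F5 | step 8 | (16S)-1-(3,5-bis(benzyloxy)phenyl)-16-(tert-butyldimethylsilyloxy)heptadecan-8-one | C[C@H](O[Si](C)(C)C(C)(C)C)CCCCCCCC(=O)CCCCCCCc1cc(OCc2ccccc2)cc(OCc2ccccc2)c1
F6 | step 8 | N'-[(16S)-1-(3,5-bis(benzyloxy)phenyl)-16-(tert-butyldimethylsilyloxy)heptadecan-8-ylidene]-4-methylbenzenesulfonohydrazide | C[C@H](O[Si](C)(C)C(C)(C)C)CCCCCCCC(=NNS(=O)(=O)c1ccc(C)cc1)CCCCCCCc2cc(OCc3ccccc3)cc(OCc3ccccc3)c2
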